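**Retrosynthetic overview**
- The target comes from chemoselective reduction of its (13Z)-ethyl 15-ester; the 7α-OH and the Δ8(9) alkene come from a singlet-oxygen ene reaction on a 6β-acetoxy-Δ7 alkene.
- Key cut, C12–C13: a primary C12 bromide is joined to ethyl (Z)-3-(chlorozincio)but-2-enoate, a β-acylvinyl anion (sp2 homoenolate, d3) reagent. Both carbons are natively electrophilic, and the reagent brings in the 13Z geometry.
- The 6β-oxygen comes from α-face hydride reduction of a 7-en-6-one, itself made by allylic oxidation of a Δ7 tetranorlabdene ester.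
- The Δ7 ester comes from (+)-sclareolide by lactone opening, exocyclic dehydration and alkene isomerisation.
- Ring order: no ring is formed; the trans-decalin (rings A and B, C5 and C10 configuration) is taken intact from sclareolide.

Assumption: labdane numbering is used throughout, and the target is read as (13Z)-6β-acetoxylabda-8,13-diene-7α,15-diol of the normal (sclareol) series, with 5α-H and 10β-CH3.

**Step 1**
Reactants: 1 (+)-sclareolide
Product: 3 methyl 8α-hydroxy-13,14,15,16-tetranorlabdan-12-oate, via potassium carboxylate 2 (not isolated)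
Conditions: KOH (1.1 equiv), MeOH, reflux; evaporate; MeI, DMF, rt
Reagents that add atoms: potassium hydroxide [K+].[OH-]; iodomethane CI
Why: Saponification opens the γ-lactone and SN2 O-methylation of the carboxylate under non-acidic conditions prevents relactonisation, with no stereocentre touched.

**Step 2**
Reactants: 3 methyl 8α-hydroxy-13,14,15,16-tetranorlabdan-12-oate
Product: 4 methyl 13,14,15,16-tetranorlabd-8(17)-en-12-oate
Conditions: SOCl2, pyridine, CH2Cl2, −78 °C
Reagents that add atoms: none
Why: Chlorosulfite formation and pyridine-mediated E2-type dehydration of the equatorial tertiary 8α-alcohol, where in the rigid trans-decalin only the C17 methyl hydrogens can lie anti-periplanar to the leaving group, so the exocyclic alkene is the major product (any minor Δ7 isomer converges in step 3).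

**Step 3**
Reactants: 4 methyl 13,14,15,16-tetranorlabd-8(17)-en-12-oate
Product: 5 methyl 13,14,15,16-tetranorlabd-7-en-12-oate
Conditions: Co(salen-tBu,tBu)Cl (3 mol %), PhSiH3 (6 mol %), benzene, rt
Reagents that add atoms: none
Why: Cobalt-hydride MHAT alkene isomerisation (Shenvi type), in which H-atom transfer to the =CH2 gives the tertiary C8 radical and H-atom return from the less hindered axial C7–H gives the trisubstituted Δ7 alkene, which is inert to further MHAT, so C9 keeps its configuration.

**Step 4**
Reactants: 5 methyl 13,14,15,16-tetranorlabd-7-en-12-oate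
Product: 6 methyl 6-oxo-13,14,15,16-tetranorlabd-7-en-12-oate
Conditions: Na2CrO4, NaOAc, AcOH/Ac2O, benzene, 55 °C
Reagents that add atoms: sodium chromate [Na+].[Na+].[O-][Cr](=O)(=O)[O-]
Why: Chromium(VI) allylic oxidation of C6, the only ring CH2 flanking the Δ7 alkene, gives the conjugated 7-en-6-one, with C5 remaining in the thermodynamically preferred trans fusion.

**Step 5**
Reactants: 6 methyl 6-oxo-13,14,15,16-tetranorlabd-7-en-12-oate
Product: 7 13,14,15,16-tetranorlabd-7-ene-6β,12-diol
Conditions: LiAlH4, THF, 0 °C; aq. NaOH work-up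
Reagents that add atoms: none
Why: LiAlH4 1,2-reduction of the β,β-disubstituted enone with hydride delivered from the open α-face (the β-face is blocked by the syn-axial C4β and C10 methyls) sets the axial 6β-OH, and the ester is reduced to the primary alcohol in the same operation.

**Step 6**
Reactants: 7 13,14,15,16-tetranorlabd-7-ene-6β,12-diol
Product: 8 12-bromo-13,14,15,16-tetranorlabd-7-en-6β-ol
Conditions: CBr4 (1.05 equiv), PPh3, CH2Cl2, 0 °C
Reagents that add atoms: tetrabromomethane BrC(Br)(Br)Br
Why: Appel bromination is selective for the primary alcohol because the axial 6β-allylic alcohol, flanked by two syn-axial methyls, does not react with one equivalent of reagent at 0 °C.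

**Step 7**
Reactants: 9 ethyl but-2-ynoate
Product: 10 ethyl (Z)-3-iodobut-2-enoate
Conditions: NaI, AcOH, 115 °C
Reagents that add atoms: sodium iodide [Na+].[I-]
Why: Conjugate hydroiodination of the ynoate proceeds by anti addition, giving the (Z)-β-iodoenoate with iodine cis to the ester.

**Step 8**
Reactants: 8 12-bromo-13,14,15,16-tetranorlabd-7-en-6β-ol; 10 ethyl (Z)-3-iodobut-2-enoate
Product: 13 ethyl (13Z)-6β-hydroxylabda-7,13-dien-15-oate, via magnesiated enoate 11 (not isolated), via zinc enoate 12 (not isolated)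
Conditions: 10 (2.5 equiv), i-PrMgCl·LiCl (2.4 equiv), THF, −40 °C; ZnCl2 (2.6 equiv), −40 °C to rt; then 8, Pd2(dba)3 (2 mol %), PCyp3 (8 mol %), N-methylimidazole, THF/NMP 2:1, 80 °C
Reagents that add atoms: none
Why: Proposed new method: I/Mg exchange gives the carbonyl-chelated, configurationally stable (Z)-β-magnesio enoate, zinc transmetalation turns it into a β-acylvinyl anion (sp2 homoenolate, d3) reagent whose normally electrophilic β-carbon is now the nucleophile, and Pd/PCyp3-catalysed alkyl–alkenyl Negishi coupling (SN2-type oxidative addition of the primary C12–Br, transmetalation, reductive elimination with retention of alkene geometry, the bulky trialkylphosphine suppressing β-hydride elimination and the excess zinc reagent covering the one free OH) joins two natively electrophilic carbons and sets 13Z directly, the closest known reactions being Fu-type Negishi coupling of unactivated primary alkyl bromides with alkenylzinc halides and electrophile trapping of Knochel-type (Z)-3-magnesiated enoates.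

**Step 9**
Reactants: 13 ethyl (13Z)-6β-hydroxylabda-7,13-dien-15-oate
Product: 14 ethyl (13Z)-6β-acetoxylabda-7,13-dien-15-oate
Conditions: Ac2O, DMAP, Et3N, CH2Cl2, 40 °C
Reagents that add atoms: acetic anhydride CC(=O)OC(C)=O
Why: DMAP-catalysed (Steglich-type) acyl transfer to the only hydroxyl group, with warming to overcome the hindrance of the axial 6β-OH, proceeds with retention at C6.

**Step 10**
Reactants: 14 ethyl (13Z)-6β-acetoxylabda-7,13-dien-15-oate
Product: 16 ethyl (13Z)-6β-acetoxy-7α-hydroxylabda-8,13-dien-15-oate, via allylic hydroperoxide 15 (not isolated)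
Conditions: O2, tetraphenylporphyrin (cat.), visible light, CH2Cl2, 0 °C; then PPh3, rt
Reagents that add atoms: oxygen O=O
Why: Schenck ene reaction, in which singlet oxygen bonds to C7 from the α-face (the β-face is shielded by the axial C10 methyl and the 6β-acetate) and abstracts the pseudo-axial 9α-H on the same face, moving the alkene to the tetrasubstituted Δ8(9) position and setting 7α-O, while the electron-poor enoate is inert and PPh3 reduces the hydroperoxide with retention.

**Step 11**
Reactants: 16 ethyl (13Z)-6β-acetoxy-7α-hydroxylabda-8,13-dien-15-oate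
Product: 17 (13Z)-6β-acetoxylabda-8,13-diene-7α,15-diol (CNP0183298.2)
Conditions: DIBAL-H (3.05 equiv), CH2Cl2, −78 °C; Rochelle salt work-up
Reagents that add atoms: none
Why: DIBAL-H 1,2-reduction of the unhindered conjugated ethyl ester at −78 °C, where the axial 6β-acetate flanked by the syn-axial C4β and C10 methyls (as shielded as a steroidal 11β-acetate) is attacked far more slowly and the Z-alkene is untouched.

**Compound list**
1 | (+)-sclareolide (8α,12-lactone of 8α-hydroxy-13,14,15,16-tetranorlabdan-12-oic acid; 5α-H, 9α-H, 10β-CH3) | C1C[C@@]3(C)OC(=O)C[C@@H]3[C@@]2(C)CCCC(C)(C)[C@H]12 | starting material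
2 | potassium 8α-hydroxy-13,14,15,16-tetranorlabdan-12-oate | C1C[C@@](C)(O)[C@H](CC(=O)[O-])[C@@]2(C)CCCC(C)(C)[C@H]12.[K+] | intermediate
3 | methyl 8α-hydroxy-13,14,15,16-tetranorlabdan-12-oate | C1C[C@@](C)(O)[C@H](CC(=O)OC)[C@@]2(C)CCCC(C)(C)[C@H]12 | intermediate
4 | methyl 13,14,15,16-tetranorlabd-8(17)-en-12-oate (exocyclic methylene at C8) | C1CC(=C)[C@H](CC(=O)OC)[C@@]2(C)CCCC(C)(C)[C@H]12 | intermediate
5 | methyl 13,14,15,16-tetranorlabd-7-en-12-oate | C1C=C(C)[C@H](CC(=O)OC)[C@@]2(C)CCCC(C)(C)[C@H]12 | intermediate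
6 | methyl 6-oxo-13,14,15,16-tetranorlabd-7-en-12-oate | O=C1C=C(C)[C@H](CC(=O)OC)[C@@]2(C)CCCC(C)(C)[C@H]12 | intermediate
7 | 13,14,15,16-tetranorlabd-7-ene-6β,12-diol | O[C@@H]1C=C(C)[C@H](CCO)[C@@]2(C)CCCC(C)(C)[C@H]12 | intermediate
8 | 12-bromo-13,14,15,16-tetranorlabd-7-en-6β-ol | O[C@@H]1C=C(C)[C@H](CCBr)[C@@]2(C)CCCC(C)(C)[C@H]12 | intermediate
9 | ethyl but-2-ynoate | CC#CC(=O)OCC | starting material
10 | ethyl (Z)-3-iodobut-2-enoate (iodine cis to the ester) | CCOC(=O)/C=C(/C)I | intermediate
11 | ethyl (Z)-3-(chloromagnesio)but-2-enoate, LiCl complex | CCOC(=O)/C=C(/C)[Mg]Cl | intermediate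
12 | ethyl (Z)-3-(chlorozincio)but-2-enoate | CCOC(=O)/C=C(/C)[Zn]Cl | intermediate
13 | ethyl (13Z)-6β-hydroxylabda-7,13-dien-15-oate | O[C@@H]1C=C(C)[C@H](CC/C(C)=C\C(=O)OCC)[C@@]2(C)CCCC(C)(C)[C@H]12 | intermediate
14 | ethyl (13Z)-6β-acetoxylabda-7,13-dien-15-oate | CC(=O)O[C@@H]1C=C(C)[C@H](CC/C(C)=C\C(=O)OCC)[C@@]2(C)CCCC(C)(C)[C@H]12 | intermediate
15 | ethyl (13Z)-6β-acetoxy-7α-hydroperoxylabda-8,13-dien-15-oate | CC(=O)O[C@@H]1[C@@H](OO)C(C)=C(CC/C(C)=C\C(=O)OCC)[C@@]2(C)CCCC(C)(C)[C@H]12 | intermediate
16 | ethyl (13Z)-6β-acetoxy-7α-hydroxylabda-8,13-dien-15-oate | CC(=O)O[C@@H]1[C@@H](O)C(C)=C(CC/C(C)=C\C(=O)OCC)[C@@]2(C)CCCC(C)(C)[C@H]12 | intermediate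
17 | (13Z)-6β-acetoxylabda-8,13-diene-7α,15-diol (CNP0183298.2) | CC(=O)O[C@@H]1[C@@H](O)C(C)=C(CC/C(C)=C\CO)[C@@]2(C)CCCC(C)(C)[C@H]12 | target

**Step count**
Total steps: 11. Longest linear sequence: 10 (steps 1–6 and 8–11); step 7 is a one-step side branch.

**Three steps most likely to fail**

Step 8 (alkyl–alkenyl coupling of the β-zincio enoate). The risks are protonolysis of 12 by the free 6β-OH, β-hydride loss from the alkyl-palladium, and slow transmetalation of the chelated zinc reagent. Fallback, from 8 back to 13: the C12–C13 bond is made with an acyl-anion equivalent instead. Compound 8 is alkylated with 2-lithio-2-methyl-1,3-dithiane (2.2 equiv, THF, −30 to 0 °C; the first equivalent only deprotonates the 6β-OH) to give the 2-methyl-1,3-dithiane adduct F1. MeI/CaCO3 in aqueous MeCN unmasks the methyl ketone F2. Still–Gennari olefination (ethyl bis(2,2,2-trifluoroethyl)phosphonoacetate, KHMDS, 18-crown-6, THF, −78 °C) then returns to 13 after chromatographic removal of the 13E isomer; Z-selectivity on a methyl ketone is only moderate.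

Step 10 (ene regiochemistry). Abstraction of a C17 methyl hydrogen competes with abstraction of the 9α-H, and could give roughly equal amounts of the exocyclic Δ8(17) isomer. Fallback, from 14 back to 16: the exocyclic product is accepted and the alkene is moved afterwards. The same photo-oxygenation gives the exocyclic 7α-hydroperoxide F3 and PPh3 gives the exocyclic allylic alcohol F4. Cobalt-hydride MHAT isomerisation (catalyst system of step 3) then forms the C8 radical, which besides the methyl can only lose the axial 9α-H (the 7β-H is equatorial and misaligned), converging on 16.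

Step 11 (ester reduction beside the 6β-acetate). DIBAL-H may also cleave the acetate. Fallback, from 16 back to 17: selectivity is moved from reduction to solvolysis. Exhaustive LiAlH4 reduction of 16 gives the triol F5, and Ac2O/DMAP at 50 °C gives the triacetate F6. K2CO3/MeOH at 0 °C then removes the primary allylic 15-acetate and the allylic 7α-acetate while the doubly syn-axially shielded 6β-acetate stays, giving 17.

**Further compounds**
F1 | step 8 | 2-methyl-2-[2-(6β-hydroxy-13,14,15,16-tetranorlabd-7-en-12-yl)]-1,3-dithiane (dithiane carbon = C13) | O[C@@H]1C=C(C)[C@H](CCC3(C)SCCCS3)[C@@]2(C)CCCC(C)(C)[C@H]12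
F2 | step 8 | 6β-hydroxy-14,15-dinorlabd-7-en-13-one | O[C@@H]1C=C(C)[C@H](CCC(C)=O)[C@@]2(C)CCCC(C)(C)[C@H]12
F3 | step 10 | ethyl (13Z)-6β-acetoxy-7α-hydroperoxylabda-8(17),13-dien-15-oate | CC(=O)O[C@@H]1[C@@H](OO)C(=C)[C@H](CC/C(C)=C\C(=O)OCC)[C@@]2(C)CCCC(C)(C)[C@H]12
F4 | step 10 | ethyl (13Z)-6β-acetoxy-7α-hydroxylabda-8(17),13-dien-15-oate | CC(=O)O[C@@H]1[C@@H](O)C(=C)[C@H](CC/C(C)=C\C(=O)OCC)[C@@]2(C)CCCC(C)(C)[C@H]12
F5 | step 11 | (13Z)-labda-8,13-diene-6β,7α,15-triol | O[C@@H]1[C@@H](O)C(C)=C(CC/C(C)=C\CO)[C@@]2(C)CCCC(C)(C)[C@H]12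
F6 | step 11 | (13Z)-6β,7α,15-triacetoxylabda-8,13-diene | CC(=O)O[C@@H]1[C@@H](OC(C)=O)C(C)=C(CC/C(C)=C\COC(C)=O)[C@@]2(C)CCCC(C)(C)[C@H]12
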